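in all of them: free monomer 0.50 M
- larch: pre-initiator 50 mM; impurity 22 mM; run made earlier
- cedar: pre-initiator 50 mM; impurity 50 mM; run made earlier
- maple: pre-initiator 100 mM; impurity 33 mM; run made earlier
- flask: pre-initiator 50 mM; impurity 33 mM; time 30 h

| run | time / h | monomer in chains / % | free monomer / % |
|---|---|---|---|
| larch | 2.50 | 39 | 58 |
| larch | 5.00 | 46 | 47 |
| larch | 8.00 | 48 | 53 |
| larch | 10.0 | 46 | 57 |
| larch | 12.0 | 48 | 52 |
| larch | 15.0 | 47 | 56 |
| larch | 20.0 | 46 | 50 |
| cedar | 2.50 | 28 | 68 |
| cedar | 5.00 | 43 | 54 |
| cedar | 8.00 | 48 | 49 |
| cedar | 10.0 | 50 | 54 |
| cedar | 12.0 | 48 | 52 |
| cedar | 15.0 | 48 | 54 |
| cedar | 20.0 | 46 | 55 |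
| maple | 4.00 | 48 | 52 |
| maple | 8.00 | 48 | 53 |
| maple | 10.0 | 49 | 55 |
| maple | 15.0 | 45 | 53 |
| maple | 20.0 | 47 | 50 |

(scatter of a reading: 2 percentage points)

- the average divides the monomer in chains by the number of chains begun, living and dead together
- what was read earlier has a scatter of 2 percentage points, one standard deviation
- steps that have been proposed: free monomer + initiator -> living end + monomer in chains; free monomer + living end -> monomer in chains + living end; initiator + impurity -> spent initiator A; pre-initiator -> initiator; monomer in chains + living end -> free monomer + living end; 2 initiator -> spent initiator B
- the earlier runs do not show the number of chains; that part of a forecast is a guess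

- average number of monomer units in a chain (chains begun, living or dead) at 30 h
- part of the free monomer that has reacted at 30 h

The figure to weigh before you charge the next run is 0.265 M, the mean free monomer in the larch, cedar and maple runs at 15.0 h and 20.0 h, a reading that carries their scatter. Call it the balance level: the [free monomer] at which the step adding monomer to a living end and the step giving it back run equally fast (the equilibrium monomer concentration).

Both proposed steps go through a living end, so I take it that a change in [living end] moves them together. The late readings fit that: maple had twice the pre-initiator of larch, and cedar had 50 mM of impurity against 22 mM in larch, yet their late free monomer readings scatter about one level. For the flask I therefore reckon: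

reacted part = 1 − 0.265 M / 0.50 M = 47.0%

My decision is to keep the time and the pre-initiator as written and, for more monomer in chains, to raise the charge of free monomer above 0.50 M. That assumes the level holds at another charge of free monomer, which larch, cedar and maple, charged alike with free monomer, do not test. The earlier runs do not show the number of chains, so they give me no dp.

The forecast says 47.5% (46% to 49%), a little above my figure, and a dp of 11 (8 to 15), holding that “This is a propagation–depropagation ceiling, with free monomer near 0.26 M, rather than exhaustion.”

The simulation gives 47.5% reacted and a dp of 10.2.

    free monomer + initiator → living end + monomer in chains (k = 2.44 /M/min)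
    free monomer + living end → monomer in chains + living end, rate k2*[living end]*[free monomer] (k = 1.12 /M/min)
    initiator + impurity → spent initiator A (k = 59.9 /M/min)
    pre-initiator → initiator (k = 0.00706 /min)
    monomer in chains + living end → free monomer + living end, rate k5*[living end] as long as [monomer in chains] is above zero (k = 0.294 /min)
    2 initiator → spent initiator B (k = 0.439 /M/min)

At 30.0 h the flask makes monomer in chains 1.00 times as fast as it uses it up, each step taken net, while the half-life of free monomer by the adding step, 0.44 h, is short against 30 h, and 52.5% of the charge stands free, where the balance level as read makes 53.0%. Carried to a neighbour charged with 2.0 M of free monomer, the balance level as read, 0.265 M, is 13.2% of the charge, and that neighbour has 13.1% of its charge free at 30.0 h.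

The earlier runs and the new flask come from a simulation with constants of no real substance; the scatter is artificial.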